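**Retrosynthetic overview**

1. Target 31 ⇐ MnO2 oxidation of pentaol 30 ⇐ B-alkyl Suzuki union (C13–C14) of vinyl cyclohexane triol 16 with tetrahydrofuran vinyl iodide 28.
2. Cyclohexane: 16 ⇐ one-pot epoxide-initiated cation–olefin cyclisation (C6–C11) / Grob-type opening of a sacrificial ring A (C2–C3) / reduction of vinyl epoxide 14, mirroring the oxidosqualene → marneral/iridal pathway.
3. 14 ⇐ Sharpless epoxide of a tetrasubstituted allylic alcohol built from ring-A triflate 5 (from 2-methylcyclohexane-1,3-dione) and dienol 9 (from ethyl 2-methylacetoacetate).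
4. Tetrahydrofuran: 28 ⇐ carboalumination of alkyne 26 ⇐ 5-endo opening of the 18,19-epoxide by the 16-OH, from geranyl chloride and 3-(trimethylsilyl)propynal.
5. Ring order: ring A comes from the commercial dione and is sacrificed; the cyclohexane (step 11) and the tetrahydrofuran (step 17) are formed in separate branches and joined at step 19.

Assumption: locants follow iridal numbering (C1 = CHO, C3 = CH2OH, C6/C10/C11 = cyclohexane stereocentres, C16/C18/C19 = tetrahydrofuran stereocentres), and the (R,R)-TsDPEN (step 2), (S,S)-TsDPEN (step 14) and L-(+)-tartrate reagents are taken to give the configurations their usual models predict.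

**Route**

Step 1
Reactants: 1 2-methylcyclohexane-1,3-dione
Product: 2 2-(hydroxymethyl)-2-methylcyclohexane-1,3-dione
Conditions: aq. HCHO (37 %), Et3N (cat.), THF, 0 °C to rt
Reagents that add atoms: formaldehyde, C=O
Why: Base-catalysed aldol hydroxymethylation of the doubly activated C–H installs C1 and gives a prochiral quaternary dione with no stereocentre yet.

Step 2
Reactants: 2 2-(hydroxymethyl)-2-methylcyclohexane-1,3-dione
Product: 3 (2R,3R)-3-hydroxy-2-(hydroxymethyl)-2-methylcyclohexan-1-one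
Conditions: RuCl[(R,R)-TsDPEN](p-cymene) (1 mol %), HCO2H/Et3N (5:2), CH2Cl2, rt
Reagents that add atoms: none
Why: Noyori asymmetric transfer hydrogenation desymmetrises the enantiotopic carbonyls with hydride arriving anti to the hydroxymethyl arm, which sets C3 as R and thereby fixes the quaternary C2 as R (both centres are destroyed in step 11, where they relay facial control and olefin geometry).

Step 3
Reactants: 3 (2R,3R)-3-hydroxy-2-(hydroxymethyl)-2-methylcyclohexan-1-one
Product: 4 (4aR,8aR)-2,2,4a-trimethylhexahydro-4H-1,3-benzodioxin-5-one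
Conditions: Me2C(OMe)2, PPTS (cat.), CH2Cl2, rt
Reagents that add atoms: 2,2-dimethoxypropane, COC(C)(C)OC
Why: Acid-catalysed transketalisation ties the cis-1,3-diol into an acetonide that survives the base, borane and palladium steps and later serves as the fragmentation trigger.

Step 4
Reactants: 4 (4aR,8aR)-2,2,4a-trimethylhexahydro-4H-1,3-benzodioxin-5-one
Product: 5 (4aR,8aR)-2,2,4a-trimethyl-4a,7,8,8a-tetrahydro-4H-1,3-benzodioxin-5-yl trifluoromethanesulfonate
Conditions: KN(SiMe3)2, THF, −78 °C; PhNTf2, −78 to 0 °C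
Reagents that add atoms: N-phenylbis(trifluoromethanesulfonimide), O=S(=O)(N(c1ccccc1)S(=O)(=O)C(F)(F)F)C(F)(F)F
Why: The ketone can enolise only towards C6 (C2 is quaternary), so enolate O-triflation gives a single vinyl triflate.

Step 5
Reactants: 6 ethyl 2-methyl-3-oxobutanoate
Product: 7 ethyl (2E)-2-methyl-3-{[(trifluoromethyl)sulfonyl]oxy}but-2-enoate
Conditions: Tf2O, aq. Me4NOH, toluene, 5 °C
Reagents that add atoms: trifluoromethanesulfonic anhydride, O=S(=O)(OS(=O)(=O)C(F)(F)F)C(F)(F)F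
Why: O-Triflation of the non-chelated tetramethylammonium enolate gives the E enol triflate (ester trans to OTf), which fixes the geometry of the later tetrasubstituted C10=C11 olefin.

Step 6
Reactants: 7 ethyl (2E)-2-methyl-3-{[(trifluoromethyl)sulfonyl]oxy}but-2-enoate
Product: 8 ethyl (2E)-2,3-dimethylpenta-2,4-dienoate
Conditions: CH2=CHSnBu3, Pd(PPh3)4 (5 mol %), LiCl, THF, 65 °C
Reagents that add atoms: tributyl(vinyl)stannane, C=C[Sn](CCCC)(CCCC)CCCC
Why: Stille coupling proceeds with retention at the enol triflate carbon, so the vinyl group (C8–C9) ends trans to the ester.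

Step 7
Reactants: 8 ethyl (2E)-2,3-dimethylpenta-2,4-dienoate
Product: 9 (2E)-2,3-dimethylpenta-2,4-dien-1-ol
Conditions: i-Bu2AlH (2.2 equiv), CH2Cl2, −78 °C; aq. KNaC4H4O6
Reagents that add atoms: none
Why: 1,2-Reduction of the conjugated ester by i-Bu2AlH gives the allylic alcohol without touching the diene.

Step 8
Reactants: 9 (2E)-2,3-dimethylpenta-2,4-dien-1-ol; 5 (4aR,8aR)-2,2,4a-trimethyl-4a,7,8,8a-tetrahydro-4H-1,3-benzodioxin-5-yl trifluoromethanesulfonate
Product: 11 (2E)-2,3-dimethyl-5-[(4aR,8aR)-2,2,4a-trimethyl-4a,7,8,8a-tetrahydro-4H-1,3-benzodioxin-5-yl]pent-2-en-1-ol, via alkylborane 10 (not isolated)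
Conditions: 9-BBN (2.2 equiv), THF, 0 °C to rt; then 5, PdCl2(dppf) (5 mol %), AsPh3, Cs2CO3, DMF/H2O, rt
Reagents that add atoms: none
Why: 9-BBN hydroborates only the terminal vinyl of the diene and the B-alkyl Suzuki–Miyaura coupling then forms the C7–C8 bond to the hindered vinyl triflate.

Step 9
Reactants: 11 (2E)-2,3-dimethyl-5-[(4aR,8aR)-2,2,4a-trimethyl-4a,7,8,8a-tetrahydro-4H-1,3-benzodioxin-5-yl]pent-2-en-1-ol
Product: 12 {(2S,3S)-2,3-dimethyl-3-[2-((4aR,8aR)-2,2,4a-trimethyl-4a,7,8,8a-tetrahydro-4H-1,3-benzodioxin-5-yl)ethyl]oxiran-2-yl}methanol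
Conditions: Ti(OiPr)4 (10 mol %), L-(+)-diethyl tartrate (12 mol %), t-BuOOH, 4 Å MS, CH2Cl2, −20 °C
Reagents that add atoms: tert-butyl hydroperoxide, CC(C)(C)OO
Why: Katsuki–Sharpless asymmetric epoxidation touches only the allylic tetrasubstituted E olefin and sets C10 and C11 as S,S by reagent control.

Step 10
Reactants: 12 {(2S,3S)-2,3-dimethyl-3-[2-((4aR,8aR)-2,2,4a-trimethyl-4a,7,8,8a-tetrahydro-4H-1,3-benzodioxin-5-yl)ethyl]oxiran-2-yl}methanol
Product: 14 (4aR,8aR)-5-{2-[(2S,3S)-3-ethenyl-2,3-dimethyloxiran-2-yl]ethyl}-2,2,4a-trimethyl-4a,7,8,8a-tetrahydro-4H-1,3-benzodioxine, via epoxy aldehyde 13 (not isolated)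
Conditions: (COCl)2, DMSO, CH2Cl2, −78 °C; Et3N; then Ph3P=CH2 (from Ph3PCH3Br and KN(SiMe3)2), THF, −78 to 0 °C
Reagents that add atoms: methylenetriphenylphosphorane, C=P(c1ccccc1)(c1ccccc1)c1ccccc1
Why: Swern oxidation of the non-enolisable epoxy alcohol followed by Wittig methylenation installs the C12=C13 vinyl group, which is both the later coupling handle and the group that directs epoxide opening to C11.

Step 11
Reactants: 14 (4aR,8aR)-5-{2-[(2S,3S)-3-ethenyl-2,3-dimethyloxiran-2-yl]ethyl}-2,2,4a-trimethyl-4a,7,8,8a-tetrahydro-4H-1,3-benzodioxine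
Product: 16 (1S,2S,3R)-2-ethenyl-3-(3-hydroxypropyl)-4-[(2Z)-1-hydroxypropan-2-ylidene]-1,2-dimethylcyclohexan-1-ol, via seco aldehyde 15 (not isolated)
Conditions: Ph4PBF4 (10 mol %), (CF3)2CHOH, H2O (2 equiv), 0 °C, 20 min; then evaporate, MeOH, NaBH4, 0 °C
Reagents that add atoms: none
Why: Proposed new method: hydrogen-bond activation in hexafluoroisopropanol ionises the tertiary allylic C11–O bond, the ring-A alkene attacks C11 with inversion through a chair transition state on the face anti to the axial C1–O arm (setting C6 R and C11 S while C10 S is carried from the epoxide), and the resulting tertiary C7 cation is discharged by Grob-type (retro-Prins) cleavage of the C2–C3 ring bond pushed by the acetal oxygen, which opens ring A to the C3 aldehyde, gives the 2Z olefin because C1 is axial and stays tethered through the acetonide, and releases acetone before the aldehyde is reduced in the same pot; the closest known reaction types are epoxide-initiated cation–olefin cyclisation in fluorinated alcohols and the Grob fragmentation of γ-oxygenated carbocations.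

Step 12
Reactants: 17 geranyl chloride; 18 3-(trimethylsilyl)prop-2-ynal
Product: 20 rac-(5E)-6,10-dimethyl-1-(trimethylsilyl)undeca-5,9-dien-1-yn-3-ol, via geranylbarium chloride 19 (not isolated)
Conditions: BaI2, lithium biphenylide, THF, rt; 17, −78 °C; then 18, −78 °C
Reagents that add atoms: none
Why: Allylbarium (Yamamoto) addition to the aldehyde is α-selective with retention of the E olefin, giving the linear homoallylic propargylic alcohol as a racemate.

Step 13
Reactants: 20 rac-(5E)-6,10-dimethyl-1-(trimethylsilyl)undeca-5,9-dien-1-yn-3-ol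
Product: 21 (5E)-6,10-dimethyl-1-(trimethylsilyl)undeca-5,9-dien-1-yn-3-one
Conditions: Dess–Martin periodinane, NaHCO3, CH2Cl2, 0 °C
Reagents that add atoms: none
Why: Dess–Martin oxidation gives the β,γ-unsaturated ynone under buffered conditions that do not move the olefin into conjugation.

Step 14
Reactants: 21 (5E)-6,10-dimethyl-1-(trimethylsilyl)undeca-5,9-dien-1-yn-3-one
Product: 22 (3S,5E)-6,10-dimethyl-1-(trimethylsilyl)undeca-5,9-dien-1-yn-3-ol
Conditions: Ru[(S,S)-TsNCH(Ph)CH(Ph)NH](p-cymene) (1 mol %), i-PrOH, rt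
Reagents that add atoms: none
Why: Noyori asymmetric transfer hydrogenation of the ynone sets C16 as S by catalyst control.

Step 15
Reactants: 22 (3S,5E)-6,10-dimethyl-1-(trimethylsilyl)undeca-5,9-dien-1-yn-3-ol
Product: 23 (2S)-1-[(2R,3R)-3-methyl-3-(4-methylpent-3-en-1-yl)oxiran-2-yl]-4-(trimethylsilyl)but-3-yn-2-ol
Conditions: VO(acac)2 (5 mol %), t-BuOOH, 2,6-lutidine (cat.), toluene, 0 °C
Reagents that add atoms: tert-butyl hydroperoxide, CC(C)(C)OO
Why: Vanadium-catalysed hydroxyl-directed epoxidation of the homoallylic alcohol goes through a chair vanadate ester with the alkynyl group equatorial and delivers the 1,3-syn (18R,19R) epoxide, leaving the remote C22=C23 olefin untouched.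

Step 16
Reactants: 23 (2S)-1-[(2R,3R)-3-methyl-3-(4-methylpent-3-en-1-yl)oxiran-2-yl]-4-(trimethylsilyl)but-3-yn-2-ol
Product: 24 (2R)-1-[(2R,3R)-3-methyl-3-(4-methylpent-3-en-1-yl)oxiran-2-yl]-4-(trimethylsilyl)but-3-yn-2-yl 4-nitrobenzoate
Conditions: 4-O2NC6H4CO2H, PPh3, DIAD, THF, 0 °C
Reagents that add atoms: 4-nitrobenzoic acid, O=C(O)c1ccc(cc1)[N+](=O)[O-]
Why: Mitsunobu esterification inverts the propargylic C16 to R, turning the syn into the anti epoxy alcohol relationship required for the ring closure.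

Step 17
Reactants: 24 (2R)-1-[(2R,3R)-3-methyl-3-(4-methylpent-3-en-1-yl)oxiran-2-yl]-4-(trimethylsilyl)but-3-yn-2-yl 4-nitrobenzoate
Product: 26 (2S,3R,5R)-5-ethynyl-2-methyl-2-(4-methylpent-3-en-1-yl)oxolan-3-ol, via anti epoxy alcohol 25 (not isolated)
Conditions: K2CO3, MeOH, 0 °C; then solvent exchange to CH2Cl2, CSA (10 mol %), 0 °C
Reagents that add atoms: none
Why: Methanolysis frees the 16-OH and the terminal alkyne, and acid then triggers the 5-endo epoxide opening by the 16-OH at the tertiary C19 with inversion (19S, 18R retained), which forms the tetrahydrofuran with all three ring stereocentres as in the target.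

Step 18
Reactants: 26 (2S,3R,5R)-5-ethynyl-2-methyl-2-(4-methylpent-3-en-1-yl)oxolan-3-ol
Product: 28 (2S,3R,5R)-5-[(1E)-1-iodoprop-1-en-2-yl]-2-methyl-2-(4-methylpent-3-en-1-yl)oxolan-3-ol, via alkenylalane 27 (not isolated)
Conditions: Cp2ZrCl2 (0.3 equiv), AlMe3 (3 equiv), CH2Cl2, 0 °C to rt; then I2, THF, −30 °C
Reagents that add atoms: trimethylaluminium, C[Al](C)C; iodine, II
Why: Negishi zirconium-catalysed syn-carboalumination puts the methyl on C15 and aluminium on C14, and iodinolysis with retention gives the E vinyl iodide.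

Step 19
Reactants: 16 (1S,2S,3R)-2-ethenyl-3-(3-hydroxypropyl)-4-[(2Z)-1-hydroxypropan-2-ylidene]-1,2-dimethylcyclohexan-1-ol; 28 (2S,3R,5R)-5-[(1E)-1-iodoprop-1-en-2-yl]-2-methyl-2-(4-methylpent-3-en-1-yl)oxolan-3-ol
Product: 30 pentaol (the C1 alcohol corresponding to the target enal; 2Z,14E; 6R,10S,11S,16R,18R,19S), via alkylborane 29 (not isolated)
Conditions: 9-BBN (5 equiv), THF, 50 °C; then 28, PdCl2(dppf) (10 mol %), AsPh3, Cs2CO3, DMF/H2O, rt
Reagents that add atoms: none
Why: 9-BBN hydroborates only the monosubstituted vinyl group (the hydroxyls are masked in situ as borinates) and the B-alkyl Suzuki–Miyaura coupling forms C13–C14 with retention of the E vinyl geometry.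

Step 20
Reactants: 30 pentaol
Product: 31 target enal CNP0155390.1
Conditions: MnO2 (20 equiv), CH2Cl2, rt
Reagents that add atoms: none
Why: MnO2 allylic oxidation converts only the primary allylic C1 alcohol into the Z enal and leaves the saturated primary, secondary and tertiary hydroxyls untouched.

**Compound list**

1 | 2-methylcyclohexane-1,3-dione | CC1C(=O)CCCC1=O | starting material
2 | 2-(hydroxymethyl)-2-methylcyclohexane-1,3-dione | CC1(CO)C(=O)CCCC1=O | intermediate
3 | (2R,3R)-3-hydroxy-2-(hydroxymethyl)-2-methylcyclohexan-1-one | O=C1CCC[C@@H](O)[C@@]1(C)CO | intermediate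
4 | (4aR,8aR)-2,2,4a-trimethylhexahydro-4H-1,3-benzodioxin-5-one (cis-fused acetonide of 3) | O=C1CCC[C@H]2OC(C)(C)OC[C@@]12C | intermediate
5 | (4aR,8aR)-2,2,4a-trimethyl-4a,7,8,8a-tetrahydro-4H-1,3-benzodioxin-5-yl trifluoromethanesulfonate | O=S(=O)(OC1=CCC[C@H]2OC(C)(C)OC[C@@]12C)C(F)(F)F | intermediate
6 | ethyl 2-methyl-3-oxobutanoate | CCOC(=O)C(C)C(C)=O | starting material
7 | ethyl (2E)-2-methyl-3-{[(trifluoromethyl)sulfonyl]oxy}but-2-enoate | CCOC(=O)/C(C)=C(\C)OS(=O)(=O)C(F)(F)F | intermediate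
8 | ethyl (2E)-2,3-dimethylpenta-2,4-dienoate | CCOC(=O)/C(C)=C(\C)C=C | intermediate
9 | (2E)-2,3-dimethylpenta-2,4-dien-1-ol | OC/C(C)=C(\C)C=C | intermediate
10 | B-alkyl-9-BBN adduct of 9 (boron on the terminal carbon, hydroxyl as its 9-BBN borinate) | B1(OC/C(C)=C(\C)CCB2C3CCCC2CCC3)C4CCCC1CCC4 | intermediate (not isolated)
11 | (2E)-2,3-dimethyl-5-[(4aR,8aR)-2,2,4a-trimethyl-4a,7,8,8a-tetrahydro-4H-1,3-benzodioxin-5-yl]pent-2-en-1-ol | OC/C(C)=C(\C)CCC1=CCC[C@H]2OC(C)(C)OC[C@@]12C | intermediate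
12 | {(2S,3S)-2,3-dimethyl-3-[2-((4aR,8aR)-2,2,4a-trimethyl-4a,7,8,8a-tetrahydro-4H-1,3-benzodioxin-5-yl)ethyl]oxiran-2-yl}methanol | OC[C@]1(C)O[C@@]1(C)CCC2=CCC[C@H]3OC(C)(C)OC[C@@]23C | intermediate
13 | (2R,3S)-2,3-dimethyl-3-[2-((4aR,8aR)-2,2,4a-trimethyl-4a,7,8,8a-tetrahydro-4H-1,3-benzodioxin-5-yl)ethyl]oxirane-2-carbaldehyde | O=C[C@]1(C)O[C@@]1(C)CCC2=CCC[C@H]3OC(C)(C)OC[C@@]23C | intermediate (not isolated)
14 | (4aR,8aR)-5-{2-[(2S,3S)-3-ethenyl-2,3-dimethyloxiran-2-yl]ethyl}-2,2,4a-trimethyl-4a,7,8,8a-tetrahydro-4H-1,3-benzodioxine | C=C[C@]1(C)O[C@@]1(C)CCC2=CCC[C@H]3OC(C)(C)OC[C@@]23C | intermediate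
15 | 3-{(1R,2S,3S)-2-ethenyl-3-hydroxy-6-[(2Z)-1-hydroxypropan-2-ylidene]-2,3-dimethylcyclohexyl}propanal | C=C[C@@]1(C)[C@H](CCC=O)/C(=C(/C)CO)CC[C@]1(C)O | intermediate (not isolated)
16 | (1S,2S,3R)-2-ethenyl-3-(3-hydroxypropyl)-4-[(2Z)-1-hydroxypropan-2-ylidene]-1,2-dimethylcyclohexan-1-ol | C=C[C@@]1(C)[C@H](CCCO)/C(=C(/C)CO)CC[C@]1(C)O | intermediate
17 | geranyl chloride, (2E)-1-chloro-3,7-dimethylocta-2,6-diene | CC(C)=CCC/C(C)=C/CCl | starting material
18 | 3-(trimethylsilyl)prop-2-ynal | C[Si](C)(C)C#CC=O | starting material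
19 | geranylbarium chloride | CC(C)=CCC/C(C)=C/C[Ba]Cl | intermediate (not isolated)
20 | rac-(5E)-6,10-dimethyl-1-(trimethylsilyl)undeca-5,9-dien-1-yn-3-ol | CC(C)=CCC/C(C)=C/CC(O)C#C[Si](C)(C)C | intermediate
21 | (5E)-6,10-dimethyl-1-(trimethylsilyl)undeca-5,9-dien-1-yn-3-one | CC(C)=CCC/C(C)=C/CC(=O)C#C[Si](C)(C)C | intermediate
22 | (3S,5E)-6,10-dimethyl-1-(trimethylsilyl)undeca-5,9-dien-1-yn-3-ol | CC(C)=CCC/C(C)=C/C[C@H](O)C#C[Si](C)(C)C | intermediate
23 | (2S)-1-[(2R,3R)-3-methyl-3-(4-methylpent-3-en-1-yl)oxiran-2-yl]-4-(trimethylsilyl)but-3-yn-2-ol | CC(C)=CCC[C@@]1(C)O[C@@H]1C[C@H](O)C#C[Si](C)(C)C | intermediate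
24 | (2R)-1-[(2R,3R)-3-methyl-3-(4-methylpent-3-en-1-yl)oxiran-2-yl]-4-(trimethylsilyl)but-3-yn-2-yl 4-nitrobenzoate | CC(C)=CCC[C@@]1(C)O[C@@H]1C[C@@H](OC(=O)c1ccc(cc1)[N+](=O)[O-])C#C[Si](C)(C)C | intermediate
25 | (2R)-1-[(2R,3R)-3-methyl-3-(4-methylpent-3-en-1-yl)oxiran-2-yl]but-3-yn-2-ol | CC(C)=CCC[C@@]1(C)O[C@@H]1C[C@@H](O)C#C | intermediate (not isolated)
26 | (2S,3R,5R)-5-ethynyl-2-methyl-2-(4-methylpent-3-en-1-yl)oxolan-3-ol | CC(C)=CCC[C@]1(C)O[C@@H](C#C)C[C@H]1O | intermediate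
27 | alkenylalane from 26 (dimethylalanyl on C14, methyl on C15, 18-OH as dimethylaluminium alkoxide) | CC(C)=CCC[C@]1(C)O[C@@H](/C(C)=C/[Al](C)C)C[C@H]1O[Al](C)C | intermediate (not isolated)
28 | (2S,3R,5R)-5-[(1E)-1-iodoprop-1-en-2-yl]-2-methyl-2-(4-methylpent-3-en-1-yl)oxolan-3-ol | CC(C)=CCC[C@]1(C)O[C@@H](/C(C)=C/I)C[C@H]1O | intermediate
29 | B-alkyl-9-BBN adduct of 16 (boron on C13, primary hydroxyls as 9-BBN borinates) | B1(CC[C@@]2(C)[C@H](CCCOB3C4CCCC3CCC4)/C(=C(/C)COB3C4CCCC3CCC4)CC[C@]2(C)O)C5CCCC1CCC5 | intermediate (not isolated)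
30 | pentaol, the C1 alcohol of the target (2Z,14E; 6R,10S,11S,16R,18R,19S) | CC(C)=CCC[C@]1(C)O[C@@H](/C(C)=C/CC[C@@]2(C)[C@H](CCCO)/C(=C(/C)CO)CC[C@]2(C)O)C[C@H]1O | intermediate
31 | CNP0155390.1 | CC(C)=CCC[C@]1(C)O[C@@H](/C(C)=C/CC[C@@]2(C)[C@H](CCCO)/C(=C(/C)C=O)CC[C@]2(C)O)C[C@H]1O | target

**Step count**

Total steps: 20. Longest linear sequence: 10 steps, from 2-methylcyclohexane-1,3-dione 1 (steps 1–4, then 8–11, 19 and 20). The branch from 6 (steps 5–7, then 8–11, 19 and 20) and the branch from 17 (steps 12–18, then 19 and 20) are 9 steps each.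

**Three steps most likely to fail, with fallbacks**

Step 11 (cyclisation/fragmentation cascade). The C7 cation may lose a proton, expel C1 by cleaving the exocyclic C1–C2 bond instead of the C2–C3 ring bond, or the liberated aldehyde may re-close onto the new olefin, instead of giving clean ring-A opening. The fallback drops ring A and the fragmentation and closes the cyclohexane by a vinylogous Mukaiyama-type epoxide opening; it sets out from 6 and 9 and returns at 16. The dianion of 6 (NaH, then n-BuLi) is alkylated at the γ-carbon with tert-butyl(3-iodopropoxy)dimethylsilane to give ethyl 7-[(tert-butyldimethylsilyl)oxy]-2-methyl-3-oxoheptanoate F1. NaH and PhNTf2 convert it into the enol triflate F2. B-alkyl Suzuki coupling of F2 with alkylborane 10 (from 9 and 9-BBN) gives the allylic alcohol enoate F3, and Sharpless epoxidation as in step 9 gives the epoxy alcohol F4. Swern oxidation gives the epoxy aldehyde F5 (not isolated), and Wittig methylenation gives the vinyl epoxide F6. LiN(i-Pr)2 and Me3SiCl give the extended silyl ketene acetal F7 (not isolated), which on BF3·OEt2 attacks C11 through its γ-carbon (C6) in the same chair mode to give the cyclohexane enoate F8; the 2Z isomer is expected to predominate because the ester can twist out of plane next to the C6 substituent more easily than the methyl group can be accommodated there, and the mixture is equilibrated with catalytic iodine if needed. i-Bu2AlH reduces F8 to the allylic alcohol silyl ether F9, and Bu4NF returns to 16.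

Step 15 (directed epoxidation). With a slim alkynyl group on the carbinol the syn preference may be modest, and the epoxy alcohol may cyclise prematurely to the C16-epimeric tetrahydrofuran. The fallback sets the epoxide by catalyst control on the already correct C16 epimer, so no inversion is needed; it sets out from 21 and returns at 25 (and hence 26). Ketone 21 is reduced with Ru[(R,R)-TsNCH(Ph)CH(Ph)NH](p-cymene) in i-PrOH to the (3R)-alcohol F10. Epoxidation with Zr(OtBu)4, a chiral bishydroxamic acid ligand and cumene hydroperoxide (the ligand enantiomer matched to the 18R,19R epoxide) gives the anti epoxy alcohol F11. K2CO3 in MeOH removes the silyl group to give 25, which is cyclised with CSA as in step 17.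

Step 19 (hydroboration and coupling of an unprotected triol). Borinate formation and the neopentyl position of the vinyl group may make the hydroboration or the transmetallation sluggish. The fallback reverses the order of coupling and ring formation; it sets out from 14 and 28 and returns at 30. Vinyl epoxide 14 is hydroborated with 9-BBN to the alkylborane F12 (not isolated), which is coupled with 28 (PdCl2(dppf), AsPh3, Cs2CO3) to give the side-chain-bearing epoxide F13, and the conditions of step 11 applied to F13 give 30 directly.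

Further compounds
F1 | step 11 | ethyl 7-[(tert-butyldimethylsilyl)oxy]-2-methyl-3-oxoheptanoate | CCOC(=O)C(C)C(=O)CCCCO[Si](C)(C)C(C)(C)C
F2 | step 11 | ethyl 7-[(tert-butyldimethylsilyl)oxy]-2-methyl-3-{[(trifluoromethyl)sulfonyl]oxy}hept-2-enoate | CCOC(=O)C(C)=C(CCCCO[Si](C)(C)C(C)(C)C)OS(=O)(=O)C(F)(F)F
F3 | step 11 | ethyl (6E)-3-{4-[(tert-butyldimethylsilyl)oxy]butyl}-8-hydroxy-2,6,7-trimethylocta-2,6-dienoate | CCOC(=O)C(C)=C(CCCCO[Si](C)(C)C(C)(C)C)CC/C(C)=C(\C)CO
F4 | step 11 | (10S,11S)-epoxy alcohol from F3 | CCOC(=O)C(C)=C(CCCCO[Si](C)(C)C(C)(C)C)CC[C@]1(C)O[C@@]1(C)CO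
F5 | step 11 | (10S,11R)-epoxy aldehyde from F4 | CCOC(=O)C(C)=C(CCCCO[Si](C)(C)C(C)(C)C)CC[C@]1(C)O[C@@]1(C)C=O
F6 | step 11 | (10S,11S)-vinyl epoxide from F5 | CCOC(=O)C(C)=C(CCCCO[Si](C)(C)C(C)(C)C)CC[C@]1(C)O[C@@]1(C)C=C
F7 | step 11 | extended trimethylsilyl ketene acetal of F6 | CCOC(O[Si](C)(C)C)=C(C)C(=CCCCO[Si](C)(C)C(C)(C)C)CC[C@]1(C)O[C@@]1(C)C=C
F8 | step 11 | ethyl (2Z)-2-[(2R,3S,4S)-2-{3-[(tert-butyldimethylsilyl)oxy]propyl}-3-ethenyl-4-hydroxy-3,4-dimethylcyclohexylidene]propanoate | C=C[C@@]1(C)[C@H](CCCO[Si](C)(C)C(C)(C)C)/C(=C(/C)C(=O)OCC)CC[C@]1(C)O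
F9 | step 11 | C3 tert-butyldimethylsilyl ether of 16 | C=C[C@@]1(C)[C@H](CCCO[Si](C)(C)C(C)(C)C)/C(=C(/C)CO)CC[C@]1(C)O
F10 | step 15 | (3R,5E)-6,10-dimethyl-1-(trimethylsilyl)undeca-5,9-dien-1-yn-3-ol | CC(C)=CCC/C(C)=C/C[C@@H](O)C#C[Si](C)(C)C
F11 | step 15 | (2R)-1-[(2R,3R)-3-methyl-3-(4-methylpent-3-en-1-yl)oxiran-2-yl]-4-(trimethylsilyl)but-3-yn-2-ol | CC(C)=CCC[C@@]1(C)O[C@@H]1C[C@@H](O)C#C[Si](C)(C)C
F12 | step 19 | B-alkyl-9-BBN adduct of 14 (boron on C13) | B1(CC[C@]2(C)O[C@@]2(C)CCC3=CCC[C@H]4OC(C)(C)OC[C@@]34C)C5CCCC1CCC5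
F13 | step 19 | coupling product of 14 and 28 (10S,11S epoxide, ring-A acetonide and tetrahydrofuran side chain) | CC(C)=CCC[C@]1(C)O[C@@H](/C(C)=C/CC[C@]2(C)O[C@@]2(C)CCC3=CCC[C@H]4OC(C)(C)OC[C@@]34C)C[C@H]1O
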